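**Plan**

- Retrosynthetically, the MOM group on O2' is removed and the two C–C bonds that hold the 1,1-dimethylallyl groups at C6 and C5' are cut back to O7 and O4' prenyl ethers (retro-Claisen).
- Ring C is then opened at C4–C4a and O1–C8a. Ring C (O1, C2, C3, C4, C4a, C8a) joins ring A through the neighbouring carbons C4a (carbon link) and C8a (oxygen link), with O7 meta to C8a and para to C4a. This is the ortho/ipso pattern a 3-oxygenated aryl iodide offers to palladium/norbornene catalysis.
- The partner is a ring B 2-aryl-3-bromopropan-1-ol, traced through its prochiral 2-aryl-propane-1,3-diol to an aryl malonate and a regiodefined iodo-resorcinol diether.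
- Forward: ring B iodide, malonate, diol, desymmetrised bromo alcohol; ring C is closed onto the ring A iodide in one operation; debenzylation, twofold O-prenylation, double Claisen rearrangement and MOM removal finish the synthesis.
- The only stereocentre, C3, comes from lipase desymmetrisation of the prochiral diol and is a spectator afterwards (R in the chroman series).

Key step: step 9

Assumption: the lipase of step 5 is taken to acetylate the enantiotopic CH2OH arm that leads to the (S)-monoacetate. This sense must be confirmed on the ortho-oxygenated aryl diol; an enzyme of opposite sense is accommodated by the hydrolytic variant given under the fallbacks.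

**Route**

Step 1
Reactants: 1 3-(benzyloxy)phenol
Product: 2 5-(benzyloxy)-2-iodophenol
Conditions: I2, NaHCO3, THF/H2O, 0 °C to rt
Reagents that add atoms: iodine, II
Why: Electrophilic aromatic iodination of the phenoxide should go to the carbon ortho to the hydroxyl and para to the benzyloxy group, because the other activated positions lie next to the bulkier benzyl ether or between the two oxygens; any 4-iodo isomer is removed by chromatography.

Step 2
Reactants: 2 5-(benzyloxy)-2-iodophenol
Product: 3 4-(benzyloxy)-1-iodo-2-(methoxymethoxy)benzene
Conditions: MOMCl, K2CO3, acetone, 0 °C to rt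
Reagents that add atoms: chloromethyl methyl ether, COCCl
Why: Williamson-type O-alkylation of the acidic ortho-iodophenoxide with the reactive α-chloro ether gives the base-stable MOM acetal that keeps O2' apart from the two benzyl-protected oxygens.

Step 3
Reactants: 3 4-(benzyloxy)-1-iodo-2-(methoxymethoxy)benzene; 4 diethyl malonate
Product: 5 diethyl 2-[4-(benzyloxy)-2-(methoxymethoxy)phenyl]malonate
Conditions: CuI (cat.), 2-picolinic acid (cat.), Cs2CO3, 1,4-dioxane, 70 °C
Reagents that add atoms: none
Why: Copper-catalysed Ullmann–Hurtley-type C-arylation of the malonate anion by an aryl iodide tolerates ortho alkoxy groups and leaves the benzyl and MOM ethers untouched.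

Step 4
Reactants: 5 diethyl 2-[4-(benzyloxy)-2-(methoxymethoxy)phenyl]malonate
Product: 6 2-[4-(benzyloxy)-2-(methoxymethoxy)phenyl]propane-1,3-diol
Conditions: LiAlH4, THF, 0 °C to rt; Fieser work-up
Reagents that add atoms: none
Why: Hydride reduction of both esters gives the prochiral 2-aryl-1,3-diol, the malonate being added slowly to excess hydride to limit unproductive enolate formation, while the ethers are inert.

Step 5
Reactants: 6 2-[4-(benzyloxy)-2-(methoxymethoxy)phenyl]propane-1,3-diol
Product: 7 (S)-2-[4-(benzyloxy)-2-(methoxymethoxy)phenyl]-3-hydroxypropyl acetate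
Conditions: lipase PS (Burkholderia cepacia, immobilised), vinyl acetate, t-BuOMe, 25 °C
Reagents that add atoms: vinyl acetate, CC(=O)OC=C
Why: Lipase-catalysed irreversible transesterification desymmetrises the prochiral diol, the chiral acyl-enzyme pocket selecting one enantiotopic hydroxymethyl arm and so setting the centre that becomes C3, with vinyl alcohol leaving as acetaldehyde.

Step 6
Reactants: 7 (S)-2-[4-(benzyloxy)-2-(methoxymethoxy)phenyl]-3-hydroxypropyl acetate
Product: 8 (R)-2-[4-(benzyloxy)-2-(methoxymethoxy)phenyl]-3-bromopropyl acetate
Conditions: CBr4, PPh3, CH2Cl2, 0 °C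
Reagents that add atoms: carbon tetrabromide, BrC(Br)(Br)Br
Why: Appel bromination displaces the primary oxyphosphonium by bromide without touching the stereocentre, and the neutral medium avoids the 1,3-acetyl shift that would racemise the monoacetate (the change of descriptor from S to R is a priority effect only).

Step 7
Reactants: 8 (R)-2-[4-(benzyloxy)-2-(methoxymethoxy)phenyl]-3-bromopropyl acetate
Product: 9 (R)-2-[4-(benzyloxy)-2-(methoxymethoxy)phenyl]-3-bromopropan-1-ol
Conditions: K2CO3 (cat.), MeOH, 0 °C
Reagents that add atoms: none
Why: Zemplén-type transesterification removes the acetate as methyl acetate at a temperature at which the primary bromide should neither close to an oxetane nor eliminate.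

Step 8
Reactants: 10 3-iodophenol
Product: 11 1-(benzyloxy)-3-iodobenzene
Conditions: BnBr, K2CO3, acetone, reflux
Reagents that add atoms: benzyl bromide, BrCc1ccccc1
Why: Williamson etherification of the phenoxide with a benzylic bromide gives the ring A iodide whose oxygen is meta to iodine.

Step 9
Reactants: 9 (R)-2-[4-(benzyloxy)-2-(methoxymethoxy)phenyl]-3-bromopropan-1-ol; 11 1-(benzyloxy)-3-iodobenzene
Product: 12 (3R)-7-(benzyloxy)-3-[4-(benzyloxy)-2-(methoxymethoxy)phenyl]chroman
Conditions: Pd(OAc)2 (10 mol %), RuPhos (20 mol %), 1-methylnorbornene (1 equiv), Cs2CO3 (3 equiv), 1,4-dioxane, 100 °C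
Reagents that add atoms: none
Why: Proposed new method: zerovalent palladium should add to the C–I bond of 11, the norbornene inserts and the ortho C–H para to the benzyloxy group (C4 of 11, the later C4a) is palladated; the divalent palladacycle then takes up the primary bromide of 9 by SN2-type oxidative addition to a tetravalent palladium species that reductively eliminates the C4–C4a bond, the norbornene is expelled by β-carbon elimination, and the pendant alkoxide binds palladium and closes C8a–O1 by C–O reductive elimination. The closest known reactions are the palladium/norbornene annulations of aryl iodides with epoxides to 2,3-dihydrobenzofurans and with bromoalkylamines to indolines and tetrahydroquinolines; the six-membered ipso etherification with a free bromo alcohol is the untested extension. Ring C closes by intramolecular aryl–oxygen reductive elimination from a seven-membered aryl palladium alkoxide chelate, the tether making this termination faster than any intermolecular one. No stereocentre is formed, and C3, which carries no acidic or metal-bound bond, should keep the configuration set in step 5. The step needs alkylation once and only at the ortho carbon para to the benzyloxy group, which the hindrance of the position between iodine and oxygen (C2 of 11, the later C8) and the bridgehead methyl group of the norbornene, which favours its extrusion after a single alkylation, are meant to secure. It also needs C–O reductive elimination to outrun β-hydride elimination of the primary alkoxide, for which the bulky electron-rich biaryl phosphine and a carbonate base in a weakly polar solvent are chosen.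

Step 10
Reactants: 12 (3R)-7-(benzyloxy)-3-[4-(benzyloxy)-2-(methoxymethoxy)phenyl]chroman
Product: 13 (3R)-3-[4-hydroxy-2-(methoxymethoxy)phenyl]chroman-7-ol
Conditions: H2 (1 atm), Pd/C, EtOAc/MeOH, rt
Reagents that add atoms: none
Why: Catalytic hydrogenolysis cleaves both benzylic C–O bonds, while the MOM acetal, the chroman ether and the stereocentre (not benzylic to oxygen) are inert.

Step 11
Reactants: 13 (3R)-3-[4-hydroxy-2-(methoxymethoxy)phenyl]chroman-7-ol; 14 prenyl bromide (1-bromo-3-methylbut-2-ene)
Product: 15 (3R)-3-[2-(methoxymethoxy)-4-(3-methylbut-2-en-1-yloxy)phenyl]-7-(3-methylbut-2-en-1-yloxy)chroman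
Conditions: prenyl bromide (2.5 equiv in all), K2CO3 (3 equiv), acetone, 50 °C
Reagents that add atoms: prenyl bromide (second equivalent of 14), CC(C)=CCBr
Why: Twofold Williamson etherification, one molecule of prenyl bromide being consumed by each of the two phenoxides at its primary allylic carbon (SN2, no allylic transposition), places a prenyl group on O7 and on O4', O2' being masked.

Step 12
Reactants: 15 (3R)-3-[2-(methoxymethoxy)-4-(3-methylbut-2-en-1-yloxy)phenyl]-7-(3-methylbut-2-en-1-yloxy)chroman
Product: 16 (3R)-3-[4-hydroxy-2-(methoxymethoxy)-5-(2-methylbut-3-en-2-yl)phenyl]-6-(2-methylbut-3-en-2-yl)chroman-7-ol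
Conditions: N,N-diethylaniline, 200 °C, sealed tube
Reagents that add atoms: none
Why: Two aromatic Claisen ([3,3]-sigmatropic) rearrangements deliver each prenyl group with allylic inversion, as a 2-methylbut-3-en-2-yl group, to the ortho carbon para to the other ring oxygen (C6 and C5'), since the alternative ortho carbons C8 and C3' are flanked by two oxygens, as is general for 2-alkoxy-4-prenyloxy arenes, and the basic solvent suppresses acid-induced cyclisation of the products.

Step 13
Reactants: 16 (3R)-3-[4-hydroxy-2-(methoxymethoxy)-5-(2-methylbut-3-en-2-yl)phenyl]-6-(2-methylbut-3-en-2-yl)chroman-7-ol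
Product: 17 manuifolin E, (3R)-3-[2,4-dihydroxy-5-(2-methylbut-3-en-2-yl)phenyl]-6-(2-methylbut-3-en-2-yl)chroman-7-ol
Conditions: HCl (cat.), MeOH, 40 °C
Reagents that add atoms: none
Why: Acid-catalysed acetal exchange removes the MOM group as dimethoxymethane, and the monosubstituted alkenes of the 1,1-dimethylallyl groups are too weakly basic to be protonated under these dilute conditions.

**Compound list**

1 | 3-(benzyloxy)phenol | Oc1cccc(OCc2ccccc2)c1 | starting material
2 | 5-(benzyloxy)-2-iodophenol | Oc1cc(OCc2ccccc2)ccc1I | intermediate
3 | 4-(benzyloxy)-1-iodo-2-(methoxymethoxy)benzene | COCOc1cc(OCc2ccccc2)ccc1I | intermediate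
4 | diethyl malonate | CCOC(=O)CC(=O)OCC | starting material
5 | diethyl 2-[4-(benzyloxy)-2-(methoxymethoxy)phenyl]malonate | CCOC(=O)C(C(=O)OCC)c1ccc(OCc2ccccc2)cc1OCOC | intermediate
6 | 2-[4-(benzyloxy)-2-(methoxymethoxy)phenyl]propane-1,3-diol | OCC(CO)c1ccc(OCc2ccccc2)cc1OCOC | intermediate
7 | (S)-2-[4-(benzyloxy)-2-(methoxymethoxy)phenyl]-3-hydroxypropyl acetate | CC(=O)OC[C@@H](c1ccc(OCc2ccccc2)cc1OCOC)CO | intermediate
8 | (R)-2-[4-(benzyloxy)-2-(methoxymethoxy)phenyl]-3-bromopropyl acetate | CC(=O)OC[C@@H](c1ccc(OCc2ccccc2)cc1OCOC)CBr | intermediate
9 | (R)-2-[4-(benzyloxy)-2-(methoxymethoxy)phenyl]-3-bromopropan-1-ol | OC[C@@H](c1ccc(OCc2ccccc2)cc1OCOC)CBr | intermediate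
10 | 3-iodophenol | Oc1cccc(I)c1 | starting material
11 | 1-(benzyloxy)-3-iodobenzene | Ic1cccc(OCc2ccccc2)c1 | intermediate
12 | (3R)-7-(benzyloxy)-3-[4-(benzyloxy)-2-(methoxymethoxy)phenyl]chroman | c1ccc(COc2ccc3c(c2)OC[C@@H](c2ccc(OCc4ccccc4)cc2OCOC)C3)cc1 | intermediate
13 | (3R)-3-[4-hydroxy-2-(methoxymethoxy)phenyl]chroman-7-ol | Oc1ccc2c(c1)OC[C@@H](c1ccc(O)cc1OCOC)C2 | intermediate
14 | prenyl bromide (1-bromo-3-methylbut-2-ene) | CC(C)=CCBr | starting material
15 | (3R)-3-[2-(methoxymethoxy)-4-(3-methylbut-2-en-1-yloxy)phenyl]-7-(3-methylbut-2-en-1-yloxy)chroman | CC(C)=CCOc1ccc2c(c1)OC[C@@H](c1ccc(OCC=C(C)C)cc1OCOC)C2 | intermediate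
16 | (3R)-3-[4-hydroxy-2-(methoxymethoxy)-5-(2-methylbut-3-en-2-yl)phenyl]-6-(2-methylbut-3-en-2-yl)chroman-7-ol | C=CC(C)(C)c1cc2c(cc1O)OC[C@@H](c1cc(C(C)(C)C=C)c(O)cc1OCOC)C2 | intermediate
17 | manuifolin E | C=CC(C)(C)c1cc2c(cc1O)OC[C@@H](c1cc(C(C)(C)C=C)c(O)cc1O)C2 | target

**Count and risks**

Total step count: 13. Longest linear sequence: 12 steps (steps 1 to 7 and 9 to 13); step 8 is a one-step side branch.

Steps most likely to fail:

1. Step 9. The annulation may be diverted by β-hydride elimination from the aryl palladium alkoxide before C–O bond formation, by failure of the norbornene to leave after one alkylation (further ortho functionalisation or norbornene-containing products), by sluggish oxidative addition of the β-branched bromide, or by base-induced loss of HBr from 9 before it is captured. The fallback uses known chemistry, sets out from 9 and uses phenol 2, which the route already makes. Mitsunobu etherification of 9 with 2 (PPh3, diisopropyl azodicarboxylate, THF, 0 °C to rt) forms the O1–C2 bond first and gives (R)-4-(benzyloxy)-2-{2-[4-(benzyloxy)-2-(methoxymethoxy)phenyl]-3-bromopropoxy}-1-iodobenzene F1. Iodine–lithium exchange with t-BuLi (2 equiv, THF/Et2O, −100 °C, then −78 °C) followed by intramolecular alkylation of the aryllithium by the primary bromide (Parham cyclisation, 6-exo-tet) closes C4–C4a and comes back to the route at 12, with C3 untouched.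

2. Step 12. A prenyl group may migrate to the ortho carbon between two oxygens (C8 or C3'), and at 200 °C the ortho-allyl phenols may isomerise further (abnormal Claisen) or cyclise onto the neighbouring hydroxyl; both events must go cleanly on two rings at once. The fallback sets out from 13 and installs the side chains by cross-coupling instead. Both phenols are capped (MOMCl, 2 equiv or more, K2CO3, acetone) to give (3R)-3-[2,4-bis(methoxymethoxy)phenyl]-7-(methoxymethoxy)chroman F2. NBS (2 equiv, MeCN, 0 °C) brominates each ring para to an ether oxygen and away from the doubly flanked carbons, giving (3R)-6-bromo-3-[5-bromo-2,4-bis(methoxymethoxy)phenyl]-7-(methoxymethoxy)chroman F3. A twofold γ-selective Suzuki–Miyaura coupling with prenylboronic acid pinacol ester (2 equiv or more, Pd(OAc)2, a bulky biaryl phosphine selected for the branched product, K3PO4, THF/H2O) gives (3R)-3-[2,4-bis(methoxymethoxy)-5-(2-methylbut-3-en-2-yl)phenyl]-7-(methoxymethoxy)-6-(2-methylbut-3-en-2-yl)chroman F4. The acidic methanolysis of step 13 then removes all three MOM groups and comes back to the route at 17.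

3. Step 5. The enzyme may discriminate poorly between the enantiotopic arms of a diol with an ortho-substituted aryl group, may acylate the arm opposite to the one assumed, or may over-acylate. The fallback sets out from 6 and runs the desymmetrisation in the hydrolytic direction. Peracetylation (Ac2O, pyridine, DMAP cat., CH2Cl2) gives 2-[4-(benzyloxy)-2-(methoxymethoxy)phenyl]propane-1,3-diyl diacetate F5. Lipase-catalysed monohydrolysis in phosphate buffer (pH 7, with a cosolvent) then cleaves the arm that the same enzyme would otherwise acylate, so it gives the opposite monoacetate enantiomer, and over-hydrolysis of the minor enantiomer to the diol sharpens the enantiomeric purity. With the enzyme chosen for the required sense this comes back to the route at 7.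

**Further compounds**

F1 | step 9 | (R)-4-(benzyloxy)-2-{2-[4-(benzyloxy)-2-(methoxymethoxy)phenyl]-3-bromopropoxy}-1-iodobenzene | Ic1ccc(OCc2ccccc2)cc1OC[C@@H](c1ccc(OCc2ccccc2)cc1OCOC)CBr
F2 | step 12 | (3R)-3-[2,4-bis(methoxymethoxy)phenyl]-7-(methoxymethoxy)chroman | COCOc1ccc2c(c1)OC[C@@H](c1ccc(OCOC)cc1OCOC)C2
F3 | step 12 | (3R)-6-bromo-3-[5-bromo-2,4-bis(methoxymethoxy)phenyl]-7-(methoxymethoxy)chroman | Brc1cc2c(cc1OCOC)OC[C@@H](c1cc(Br)c(OCOC)cc1OCOC)C2
F4 | step 12 | (3R)-3-[2,4-bis(methoxymethoxy)-5-(2-methylbut-3-en-2-yl)phenyl]-7-(methoxymethoxy)-6-(2-methylbut-3-en-2-yl)chroman | C=CC(C)(C)c1cc2c(cc1OCOC)OC[C@@H](c1cc(C(C)(C)C=C)c(OCOC)cc1OCOC)C2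
F5 | step 5 | 2-[4-(benzyloxy)-2-(methoxymethoxy)phenyl]propane-1,3-diyl diacetate | CC(=O)OCC(COC(C)=O)c1ccc(OCc2ccccc2)cc1OCOC
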